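## Analysis of the target

The target 18 is a flavone, a 4H-chromen-4-one. Its benzo ring A carries a free hydroxyl at C5 and a methyl ether at C7, ring C is unsubstituted at C3, and C2 bears ring B, a phenyl ring with hydroxyls at C2' and C5', methyl ethers at C3' and C4' and a single hydrogen at C6'. There is no stereocentre, so every problem is one of regiochemistry: six oxygens must be told apart, three as phenols and three as methyl ethers, without relying on a late selective methylation or demethylation. Ring B is a 2,3-dimethoxyhydroquinone, easily oxidised to the quinone (above all in base), and should stay masked until the last step. The 2'-hydroxyl lies ortho to the bond to C2, so in an open-chain 1,3-diketone it could close ring C from the wrong side and give an isomeric chromone; it has to be blocked while ring C forms. The 5-hydroxyl is hydrogen-bonded to the C4 carbonyl and robust, and the C2–C3 double bond is the only reducible site besides protecting groups. The plan rests on the oxygen pattern of ring A: O5, O7 and O1 (on C8a) alternate as in phloroglucinol, the only methyl ether (C7) is para to the acyl-bearing C4a, and the two oxygens ortho to C4a are equivalent until one of them closes ring C. This is the pattern that results when a 4-methoxy-2-pyranone with a 2-oxoalkyl chain at C6 is opened and its chain methylene condenses onto the former lactone carbonyl, so ring A can be built with the C7 ether in place from the start.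

## Retrosynthetic reasoning

**18 to 17.** The last disconnection removes the two benzyl groups from O2' and O5' of 17. Benzyl ethers survive the lithium amide, organolithium and magnesium alkoxide steps, and come off by neutral hydrogenolysis, so the oxidation-prone hydroquinone never meets base. The benzyl group on O2' also blocks that oxygen during ring C closure.

**17 to 15.** Ring C is cut at O1–C2, giving the 1,3-diketone 15. In the forward sense a ring A hydroxyl adds to the ring B ketone (hemiketal 16) and dehydration follows. The two hydroxyls of 15 flank the acyl group symmetrically, so either closure gives 17 and the other hydroxyl becomes the chelated 5-OH. No regiochemical choice arises on ring A, and none on ring B because O2' is benzylated.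

**15 to 13 (through 14).** Ring A is cut at C4a–C8a. This reveals the open-chain ester 14, in which the future C4a is a methylene between two ketones and the future C8a is an ester carbonyl held cis to the chain by an (E)-enol ether. Compound 14 is the methanolysis product of the 4-methoxy-2-pyranone 13. The cut is made here because the pyranone already carries the C7 methyl ether on the right carbon and fixes the geometry needed for closure. The forward reaction has to open the lactone and then steer the chain into a Claisen rather than an aldol condensation; the magnesium alkoxide base of step 7 is chosen for that.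

**13 to 11 and 7.** The chain of 13 is cut between its terminal methylene (future C3) and the ring B carbonyl (future C2). This is the most convergent cut: all of ring B arrives as one acyl electrophile, amide 7, and the nucleophile is the terminal carbon of the dianion 12 of ketone 11, the most basic and most nucleophilic site. An N-methoxy-N-methylamide is preferred to a simple ester because its chelated tetrahedral adduct does not release the acidic triketone until work-up, so the product cannot quench unreacted 12.

**11 to 8 and 9.** The bond between the ring-bound methylene (future C4a) and the ketone carbon (future C4) is cut. The 6-methyl group of 8 is deprotonated as a vinylogous ester (species 10), and 9 delivers exactly one acetyl group without over-addition.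

**7 back to 1.** The carbonyl carbon of 7 is attached to the arene through aryllithium 6, made by halogen–lithium exchange on bromide 5. Compound 5 comes from bromination of the symmetric bis(benzyl) ether 4, whose two free positions are equivalent. Compound 4 arises from hydroquinone 3, the reduction product of quinone 2, and 2 comes from para-oxidation of phenol 1. Phenol 1 already holds three of the four contiguous oxygens of ring B, with the two methyl ethers in their final positions.

## Alternatives that were turned down

**Alternative 1:** Ring B is disconnected at C1'–C2'. C2' to C5' and their four oxygens are traced to dimethyl squarate A3, and C6' and C1' to an alkenyl group that already carries rings A and C. In the forward sense a vinyl-metal reagent bearing the chromone would add to one carbonyl of A3 to give the 4-alkenyl-4-hydroxycyclobutenone A2. Heating A2 opens the four-membered ring to a dienylketene, which closes by 6π electrocyclisation and tautomerises to the free hydroquinone A1 (Moore rearrangement). Hydrogenolysis of the 5-O-benzyl group of A1 would give 18.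
- For: the two methyl ethers come in with A3 and the two hydroxyls are created unprotected at C2' and C5', so the ring B pattern is fixed by construction and needs no bromination, lithiation or protecting group. On this point it is stronger than the chosen route.
- Against: the vinyl-metal reagent must carry a chromone, itself a Michael acceptor with an electrophilic carbonyl, and it must add only once to A3. The thermolysis releases an electron-rich hydroquinone at high temperature, where oxidation to the quinone is likely. Rings A and C still need a separate synthesis before the key step.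
- Comparison: it would be clearly longer and its fragment union is the weakest step. The chosen route instead obtains ring B from 1 by four ordinary steps and applies the ring-forming step to ring A, where the pyranone supplies the pattern.

**Alternative 2:** Ring C is disconnected at C3–C4 and O1–C8a. The lithium enolate of the ring B acetophenone A5 would be C-acylated by 2,6-difluoro-4-methoxybenzoyl chloride A6. The enolate oxygen of the resulting 1,3-diketone would then displace one of the two equivalent ortho fluorides (activated by the adjacent carbonyl) to give the 5-fluoroflavone A4.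
- For: the sequence is short and convergent, the two fluorides are equivalent so no regiochemical question arises, and both bond formations are reliable. In robustness of the key step it is probably stronger than the chosen route, and it is of similar length.
- Against: A4 carries fluorine where the target needs the 5-hydroxyl. A second substitution by an oxygen nucleophile is required on a chromone that can also be attacked at C2 with opening of ring C. C- versus O-acylation of the enolate has to be controlled, and A6 is a specialised building block.
- Comparison: the chosen route delivers O5 directly as a phenol and needs no heteroatom exchange on the finished heterocycle, and its ring A comes from an inexpensive pyranone.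

**Alternative 3:** Rings A and B are joined through C4a–C4, C4–C3 and O1–C2 in one operation. 2-Iodo-5-methoxybenzene-1,3-diol A7, carbon monoxide A8 and the ring B arylacetylene A9 would be coupled with a divalent palladium–phosphine precatalyst and a secondary amine. Oxidative addition of A7 to zerovalent palladium, insertion of A8 and coupling with A9 would give an ortho-hydroxyaryl ynone, and amine-assisted 6-endo closure would give A10, which is identical with 17.
- For: once the fragments exist it reaches 17 in a single step, and A7 is symmetric. In step economy at the fragment union it is stronger than the chosen route.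
- Against: A7 is electron-rich and flanked by two free hydroxyls, so oxidative addition is slow and deiodination competes. Coupling without insertion of A8 leads to a 2-arylbenzofuran, and the ynone can close 5-exo to an aurone instead of 6-endo. A9 needs two further steps from 5.
- Comparison: the outcome depends on a catalyst choosing among three pathways. The chosen route uses only polar two-electron steps with predictable regiochemistry, and its overall length is about the same.

Key step: step 7

Assumption: the 1,3-di- and 1,3,5-tricarbonyl compounds 11, 13, 14 and 15 are drawn as keto forms although they will exist largely as chelated enols, and 15 may be obtained partly as its ring-closed hemiketal 16, which step 8 converts into the same product.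

## Route

Step 1
Reactants: 1 2,3-dimethoxyphenol
Product: 2 2,3-dimethoxycyclohexa-2,5-diene-1,4-dione (2,3-dimethoxy-1,4-benzoquinone)
Conditions: (KSO3)2NO (2.2 equiv), KH2PO4 buffer, H2O/acetone, 0 °C to rt
Reagents that add atoms: potassium nitrosodisulfonate (KSO3)2NO, [K+].[K+].[O]N(S(=O)(=O)[O-])S(=O)(=O)[O-]
Why: Teuber oxidation of a phenol with a free para position; the phenoxyl radical is trapped at C4 by a second nitrosodisulfonate radical and collapses to the para-quinone, which places the fourth oxygen next to the two methyl ethers.

Step 2
Reactants: 2 2,3-dimethoxy-1,4-benzoquinone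
Product: 4 1,4-bis(benzyloxy)-2,3-dimethoxybenzene, via 2,3-dimethoxybenzene-1,4-diol 3 (not isolated)
Conditions: Na2S2O4, EtOAc/H2O, rt; organic layer dried and concentrated under Ar; then BnBr, K2CO3, DMF, 60 °C
Reagents that add atoms: benzyl bromide, BrCc1ccccc1
Why: Dithionite reduction of the quinone followed by Williamson etherification of both phenols; the air-sensitive hydroquinone is carried on crude under argon so it cannot re-oxidise.

Step 3
Reactants: 4 1,4-bis(benzyloxy)-2,3-dimethoxybenzene
Product: 5 1,4-bis(benzyloxy)-5-bromo-2,3-dimethoxybenzene
Conditions: NBS (1.05 equiv), MeCN, 0 °C to rt, dark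
Reagents that add atoms: N-bromosuccinimide, O=C1CCC(=O)N1Br
Why: Electrophilic aromatic bromination of a tetraalkoxybenzene; the two free positions are equivalent by symmetry, the first bromine slows a second substitution, and the benzyl phenyl rings are far less activated.

Step 4
Reactants: 5 1,4-bis(benzyloxy)-5-bromo-2,3-dimethoxybenzene
Product: 7 2,5-bis(benzyloxy)-N,3,4-trimethoxy-N-methylbenzamide, via the aryllithium 6 (not isolated)
Conditions: n-BuLi (1.05 equiv), THF, −78 °C; then cannulated into ClC(=O)N(OMe)Me (1.5 equiv), THF, −78 to 0 °C
Reagents that add atoms: N-methoxy-N-methylcarbamoyl chloride, CON(C)C(Cl)=O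
Why: Bromine–lithium exchange at −78 °C is faster than benzylic deprotonation, and trapping the aryllithium with the carbamoyl chloride gives the Weinreb amide directly; inverse addition to excess electrophile keeps the aryllithium from adding to the product.

Step 5
Reactants: 8 4-methoxy-6-methyl-2H-pyran-2-one; 9 N-methoxy-N-methylacetamide
Product: 11 4-methoxy-6-(2-oxopropyl)-2H-pyran-2-one, via the 6-lithiomethylpyranone 10 (not isolated)
Conditions: LiN(i-Pr)2 (1.0 equiv), THF, −78 °C; then 9 (1.1 equiv), −78 to −40 °C; aq. NH4Cl
Reagents that add atoms: none
Why: Vinylogous deprotonation of the 6-methyl group gives a dienolate that is C-acylated by the Weinreb amide; the chelated tetrahedral adduct holds back the acidic ketone until quench, so one equivalent of base suffices and over-addition is excluded.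

Step 6
Reactants: 11 4-methoxy-6-(2-oxopropyl)-2H-pyran-2-one; 7 2,5-bis(benzyloxy)-N,3,4-trimethoxy-N-methylbenzamide
Product: 13 6-{4-[2,5-bis(benzyloxy)-3,4-dimethoxyphenyl]-2,4-dioxobutyl}-4-methoxy-2H-pyran-2-one, via the 1,3-dilithio dianion 12 (not isolated)
Conditions: LiN(i-Pr)2 (2.1 equiv), THF, −78 to −20 °C; then 7 (0.85 equiv), −78 to 0 °C; aq. NH4Cl
Reagents that add atoms: none
Why: Terminal (γ) acylation of a 1,3-dicarbonyl-type dianion; the second, less stabilised carbanion at the methyl carbon is the reactive site, and the Weinreb amide adduct prevents the more acidic triketone from protonating unreacted dianion.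

Step 7
Reactants: 13 6-{4-[2,5-bis(benzyloxy)-3,4-dimethoxyphenyl]-2,4-dioxobutyl}-4-methoxy-2H-pyran-2-one
Product: 15 1-[2,5-bis(benzyloxy)-3,4-dimethoxyphenyl]-3-(2,6-dihydroxy-4-methoxyphenyl)propane-1,3-dione, via the ring-opened methyl ester 14 (not isolated)
Conditions: Mg(OMe)2 (6–8 equiv), MeOH, reflux, Ar; then cold 1 M HCl
Reagents that add atoms: none
Why: Methoxide adds to the lactone carbonyl of the magnesium-chelated substrate and opens the pyranone to ester 14, whose (2E)-enol ether, inherited from the ring, keeps the ester carbon C1 cis to the chain. The magnesium enolate carbon C6 of 14, the methylene between the C5 and C7 ketones and the future C4a, attacks the ester carbonyl, methoxide is lost and the cyclohexadienone enolises to the aromatic ring A. The closest known reaction type is the magnesium methoxide-mediated Claisen (Dieckmann-type) recyclisation of 6-(2-oxoalkyl)-4-methoxy-2-pyranones to 2,6-dihydroxy-4-methoxyphenyl ketones. Ring A closes in a 6-exo-trig mode, the ester oxygen staying outside the new ring, and no stereocentre is formed. The step needs the Claisen closure C6 to C1 to win over aldol closure of C2 onto the C7 ketone (a resorcylate), aldol closure of C4 onto the aryl ketone C9, and methanolysis of the tricarbonyl chain. Three features of the substrate favour it: C6 is the most acidic carbon and sits in a magnesium β-diketonate, the enol ether makes C2 vinylic so the aldol mode would need deprotonation at the less acidic C4, and chelation turns the ketones into poorly electrophilic enolates while the ester stays the one free acceptor. Aromatisation makes the closure irreversible, and it places the methyl ether para to the acyl group with two equivalent hydroxyls beside it.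

Step 8
Reactants: 15 1-[2,5-bis(benzyloxy)-3,4-dimethoxyphenyl]-3-(2,6-dihydroxy-4-methoxyphenyl)propane-1,3-dione
Product: 17 2-[2,5-bis(benzyloxy)-3,4-dimethoxyphenyl]-5-hydroxy-7-methoxy-4H-chromen-4-one, via the 2-hydroxyflavanone hemiketal 16 (not isolated)
Conditions: p-TsOH·H2O (0.1 equiv), toluene, 80 °C
Reagents that add atoms: none
Why: Acid-catalysed cyclodehydration of an ortho-hydroxyaryl 1,3-diketone; either equivalent ring A hydroxyl adds to the ring B ketone and loss of water gives the flavone, while the benzyl ether on O2' excludes closure onto ring B and the mild sulfonic acid leaves the benzyl ethers intact.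

Step 9
Reactants: 17 2-[2,5-bis(benzyloxy)-3,4-dimethoxyphenyl]-5-hydroxy-7-methoxy-4H-chromen-4-one
Product: 18 2-(2,5-dihydroxy-3,4-dimethoxyphenyl)-5-hydroxy-7-methoxy-4H-chromen-4-one
Conditions: H2 (1 atm), 10% Pd/C, EtOAc/MeOH, rt; filtration and concentration under Ar
Reagents that add atoms: none
Why: Catalytic hydrogenolysis of two aryl benzyl ethers under neutral conditions; the conjugated C2–C3 double bond of a flavone is normally untouched at atmospheric pressure, and the absence of base protects the liberated hydroquinone.

## Compound list

1 | 2,3-dimethoxyphenol | COc1cccc(O)c1OC | starting material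
2 | 2,3-dimethoxycyclohexa-2,5-diene-1,4-dione | COC1=C(OC)C(=O)C=CC1=O | intermediate
3 | 2,3-dimethoxybenzene-1,4-diol (not isolated) | COc1c(O)ccc(O)c1OC | intermediate
4 | 1,4-bis(benzyloxy)-2,3-dimethoxybenzene | COc1c(OCc2ccccc2)ccc(OCc2ccccc2)c1OC | intermediate
5 | 1,4-bis(benzyloxy)-5-bromo-2,3-dimethoxybenzene | COc1c(OCc2ccccc2)cc(Br)c(OCc2ccccc2)c1OC | intermediate
6 | [2,5-bis(benzyloxy)-3,4-dimethoxyphenyl]lithium (not isolated) | [Li]c1cc(OCc2ccccc2)c(OC)c(OC)c1OCc1ccccc1 | intermediate
7 | 2,5-bis(benzyloxy)-N,3,4-trimethoxy-N-methylbenzamide | CON(C)C(=O)c1cc(OCc2ccccc2)c(OC)c(OC)c1OCc1ccccc1 | intermediate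
8 | 4-methoxy-6-methyl-2H-pyran-2-one | COc1cc(C)oc(=O)c1 | starting material
9 | N-methoxy-N-methylacetamide | CON(C)C(C)=O | starting material
10 | [(4-methoxy-2-oxo-2H-pyran-6-yl)methyl]lithium (not isolated) | [Li]Cc1cc(OC)cc(=O)o1 | intermediate
11 | 4-methoxy-6-(2-oxopropyl)-2H-pyran-2-one | CC(=O)Cc1cc(OC)cc(=O)o1 | intermediate
12 | dilithium salt of the dianion of 11, deprotonated at the ring-bound CH2 and the terminal CH3 (not isolated) | [Li+].[Li+].[CH2-]C(=O)[CH-]c1cc(OC)cc(=O)o1 | intermediate
13 | 6-{4-[2,5-bis(benzyloxy)-3,4-dimethoxyphenyl]-2,4-dioxobutyl}-4-methoxy-2H-pyran-2-one | COc1cc(CC(=O)CC(=O)c2cc(OCc3ccccc3)c(OC)c(OC)c2OCc2ccccc2)oc(=O)c1 | intermediate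
14 | methyl (2E)-9-[2,5-bis(benzyloxy)-3,4-dimethoxyphenyl]-3-methoxy-5,7,9-trioxonon-2-enoate (not isolated) | COC(=O)/C=C(/OC)CC(=O)CC(=O)CC(=O)c1cc(OCc2ccccc2)c(OC)c(OC)c1OCc1ccccc1 | intermediate
15 | 1-[2,5-bis(benzyloxy)-3,4-dimethoxyphenyl]-3-(2,6-dihydroxy-4-methoxyphenyl)propane-1,3-dione | COc1cc(O)c(C(=O)CC(=O)c2cc(OCc3ccccc3)c(OC)c(OC)c2OCc2ccccc2)c(O)c1 | intermediate
16 | 2-[2,5-bis(benzyloxy)-3,4-dimethoxyphenyl]-2,5-dihydroxy-7-methoxy-2,3-dihydro-4H-chromen-4-one (racemic, not isolated) | COc1cc(O)c2c(c1)OC(O)(c1cc(OCc3ccccc3)c(OC)c(OC)c1OCc1ccccc1)CC2=O | intermediate
17 | 2-[2,5-bis(benzyloxy)-3,4-dimethoxyphenyl]-5-hydroxy-7-methoxy-4H-chromen-4-one | COc1cc(O)c2c(=O)cc(-c3cc(OCc4ccccc4)c(OC)c(OC)c3OCc3ccccc3)oc2c1 | intermediate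
18 | 2-(2,5-dihydroxy-3,4-dimethoxyphenyl)-5-hydroxy-7-methoxy-4H-chromen-4-one | COc1cc(O)c2c(=O)cc(-c3cc(O)c(OC)c(OC)c3O)oc2c1 | target

## Step count and least certain steps

Total: 9 steps. Longest linear sequence: 8 steps (steps 1, 2, 3, 4, 6, 7, 8, 9, from 1 to 18); the pyranone branch contributes step 5.

**Step 7 (key step).** The opened chain may close by an aldol pathway instead of the Claisen pathway, the tricarbonyl chain may be cleaved by methanolysis, or the lactone of the doubly deprotonated, chelated substrate may resist methoxide. The extra aryl ketone adds a second enolisable site that the simple 6-(2-oxoalkyl) cases lack, so selectivity is less assured here.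
Fallback, from 5 back to 15: bromine–lithium exchange on 5 and trapping with CO2 would give 2,5-bis(benzyloxy)-3,4-dimethoxybenzoic acid F1. Oxalyl chloride with catalytic DMF would convert it into 2,5-bis(benzyloxy)-3,4-dimethoxybenzoyl chloride F2. Commercial 1-(2,6-dihydroxy-4-methoxyphenyl)ethan-1-one F3 would be converted with LiN(SiMe3)2 (4 equiv, THF, −78 °C) into its lithium polyanion and C-aroylated by F2, a one-pot Baker–Venkataraman-type diketone synthesis that gives 15 directly.

**Step 6.** Incomplete second deprotonation, proton transfer between species, or sluggish addition of the stabilised dianion to a hindered, electron-rich amide would leave 11 and 7 unchanged or give mixtures.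
Fallback, from 7 and 11 back to 13: reduction of 7 with i-Bu2AlH (THF, −78 °C) would give 2,5-bis(benzyloxy)-3,4-dimethoxybenzaldehyde F4, a far better electrophile. Aldol addition of dianion 12 to F4 would give racemic 6-{4-[2,5-bis(benzyloxy)-3,4-dimethoxyphenyl]-4-hydroxy-2-oxobutyl}-4-methoxy-2H-pyran-2-one F5, and oxidation with Dess–Martin periodinane (NaHCO3, CH2Cl2, 0 °C) would give 13.

**Step 5.** Early collapse of the tetrahedral adduct would let the acidic product quench the carbanion, and competing ring metalation at C3 would lower conversion.
Fallback, from 8 back to 11: aldol addition of 10 to acetaldehyde would give racemic 6-(2-hydroxypropyl)-4-methoxy-2H-pyran-2-one F6, and Dess–Martin oxidation would give 11.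

**Step 4.** The ortho-lithiated benzyl ether may deprotonate its own benzylic position and rearrange (Wittig type) if the temperature rises, and a second addition of aryllithium to the product would give a benzophenone.
Fallback, from 5 back to 7 without an organolithium: aminocarbonylation of 5 with N,O-dimethylhydroxylamine hydrochloride and CO (1 atm), catalysed by zerovalent palladium generated from Pd(OAc)2 and Xantphos, with Na2CO3 in toluene at 90 °C, would give 7 in one step; no new compound is made.

**Step 9.** Partial saturation of the C2–C3 double bond on prolonged hydrogenation, and air oxidation of the liberated hydroquinone to the quinone during filtration, are the likely losses.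
Fallback, from 17 back to 18: Lewis-acid debenzylation with BCl3 and pentamethylbenzene as cation scavenger (CH2Cl2, −78 °C) would cleave both benzyl ethers without hydrogen and should leave the methyl ethers intact at that temperature; no new compound is made.

## Further compounds

F1 | step 7 | 2,5-bis(benzyloxy)-3,4-dimethoxybenzoic acid | OC(=O)c1cc(OCc2ccccc2)c(OC)c(OC)c1OCc1ccccc1
F2 | step 7 | 2,5-bis(benzyloxy)-3,4-dimethoxybenzoyl chloride | ClC(=O)c1cc(OCc2ccccc2)c(OC)c(OC)c1OCc1ccccc1
F3 | step 7 | 1-(2,6-dihydroxy-4-methoxyphenyl)ethan-1-one | CC(=O)c1c(O)cc(OC)cc1O
F4 | step 6 | 2,5-bis(benzyloxy)-3,4-dimethoxybenzaldehyde | O=Cc1cc(OCc2ccccc2)c(OC)c(OC)c1OCc1ccccc1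
F5 | step 6 | 6-{4-[2,5-bis(benzyloxy)-3,4-dimethoxyphenyl]-4-hydroxy-2-oxobutyl}-4-methoxy-2H-pyran-2-one (racemic) | COc1cc(CC(=O)CC(O)c2cc(OCc3ccccc3)c(OC)c(OC)c2OCc2ccccc2)oc(=O)c1
F6 | step 5 | 6-(2-hydroxypropyl)-4-methoxy-2H-pyran-2-one (racemic) | CC(O)Cc1cc(OC)cc(=O)o1
F0 | step 4 | none | none
F0 | step 9 | none | none
A1 | alternative 1 | 5-(benzyloxy)-2-(2,5-dihydroxy-3,4-dimethoxyphenyl)-7-methoxy-4H-chromen-4-one | COc1cc(OCc2ccccc2)c2c(=O)cc(-c3cc(O)c(OC)c(OC)c3O)oc2c1
A2 | alternative 1 | 4-{(E)-2-[5-(benzyloxy)-7-methoxy-4-oxo-4H-chromen-2-yl]ethenyl}-4-hydroxy-2,3-dimethoxycyclobut-2-en-1-one (racemic) | COC1=C(OC)C(O)(/C=C/c2cc(=O)c3c(OCc4ccccc4)cc(OC)cc3o2)C1=O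
A3 | alternative 1 | 3,4-dimethoxycyclobut-3-ene-1,2-dione (dimethyl squarate) | COC1=C(OC)C(=O)C1=O
A4 | alternative 2 | 2-[2,5-bis(benzyloxy)-3,4-dimethoxyphenyl]-5-fluoro-7-methoxy-4H-chromen-4-one | COc1cc(F)c2c(=O)cc(-c3cc(OCc4ccccc4)c(OC)c(OC)c3OCc3ccccc3)oc2c1
A5 | alternative 2 | 1-[2,5-bis(benzyloxy)-3,4-dimethoxyphenyl]ethan-1-one | CC(=O)c1cc(OCc2ccccc2)c(OC)c(OC)c1OCc1ccccc1
A6 | alternative 2 | 2,6-difluoro-4-methoxybenzoyl chloride | COc1cc(F)c(C(Cl)=O)c(F)c1
A7 | alternative 3 | 2-iodo-5-methoxybenzene-1,3-diol | COc1cc(O)c(I)c(O)c1
A8 | alternative 3 | carbon monoxide | [C-]#[O+]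
A9 | alternative 3 | 1,4-bis(benzyloxy)-5-ethynyl-2,3-dimethoxybenzene | C#Cc1cc(OCc2ccccc2)c(OC)c(OC)c1OCc1ccccc1
A10 | alternative 3 | 2-[2,5-bis(benzyloxy)-3,4-dimethoxyphenyl]-5-hydroxy-7-methoxy-4H-chromen-4-one | COc1cc(O)c2c(=O)cc(-c3cc(OCc4ccccc4)c(OC)c(OC)c3OCc3ccccc3)oc2c1
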